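**Plan**

Numbering (longipinane): C1 ketone, C2=C3(Me), C4, C5, C6 (CMe2), C7 (O-methacryloyl), C8, C9 (O-angeloyl), C10 (C–Me), C11; cyclobutane C4–C5–C11–C10; seven-membered ring C5–C6–C7–C8–C9–C10–C11.
Cuts: the two ester C–O bonds and the C1 oxo group (allylic oxidation); C5–C6 (aldol of a C7-ketone enolate at C6 onto a C5 cyclobutanone, C5–OH then removed); C5–C11 and C4–C10 (ketene–alkene [2+2], C5 = ketene carbon); C8–C9 (aldol), back to methyl geranate and methyl isopropenyl ketone.
Forward: a C15 chain (C10 + C5) is folded; the four- and six-membered rings arise together in the intramolecular cycloaddition, the seven-membered ring last by reductive aldol cyclisation.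
What makes the last closure possible: C5 and C10 sit 1,3 across the cyclobutane, and the C10 chain (C9–C8–C7) is axial, anti to the C1–C3 bridge, so it holds C6 (gem-dimethyl, α to the C7 oxygen) under the strained C5 carbonyl of a bicyclo[3.1.1]heptan-6-one.
Stereochemistry: C9 from a reagent-controlled boron aldol; C10 from the (E)-alkene geometry, and C4/C10/C11 relative to C9 from the facial selectivity of the cycloaddition; C5 from the tether; C7 from a CBS reduction; the (Z)-angelate from angelic acid.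

Key step: step 7

Remark: methyl geranate is taken as the (2E) isomer (this geometry is lost at the ketene stage in any case); chain numbering is used for 1–10 and longipinane numbering from 13 on (chain C8 = longipinane C9).

**Route**

Step 1
Reactants: 1 methyl geranate [methyl (2E)-3,7-dimethylocta-2,6-dienoate]
Product: 2 methyl (2E,6E)-8-hydroxy-3,7-dimethylocta-2,6-dienoate
Conditions: SeO2 (cat.), t-BuOOH, salicylic acid (cat.), CH2Cl2, rt
Reagents that add atoms: tert-butyl hydroperoxide CC(C)(C)OO (terminal oxygen source), selenium dioxide O=[Se]=O (catalytic oxygen carrier)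
Why: Selenium dioxide allylic hydroxylation (ene reaction, then [2,3]-sigmatropic shift) should oxidise only the (E)-methyl group of the electron-rich C6=C7 alkene, so the oxygenated carbon ends trans to the chain (6E) and the electron-poor enoate is untouched.

Step 2
Reactants: 2 methyl (2E,6E)-8-hydroxy-3,7-dimethylocta-2,6-dienoate
Product: 3 methyl (2E,6E)-3,7-dimethyl-8-oxoocta-2,6-dienoate
Conditions: MnO2, CH2Cl2, rt
Reagents that add atoms: none
Why: Manganese dioxide oxidation of the allylic alcohol should give the (E)-enal without touching the enoate or isomerising the alkene.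

Step 3
Reactants: 3 methyl (2E,6E)-3,7-dimethyl-8-oxoocta-2,6-dienoate; 4 3-methylbut-3-en-2-one
Product: 6 methyl (2E,6E,8R)-8-hydroxy-3,7,11-trimethyl-10-oxododeca-2,6,11-trienoate, via enol borinate 5 (not isolated)
Conditions: 4, (−)-Ipc2BCl, Et3N, Et2O, 0 °C; then 3, −78 → −20 °C; H2O2, pH 7 buffer, MeOH, 0 °C
Reagents that add atoms: none
Why: Boron aldol of a methyl ketone: 4 can be enolised only at its methyl group, and the diisopinocampheyl enol borinate 5 should add through a cyclic transition state to the re face of the enal (reagent control), which sets the (8R) carbinol centre that becomes C9 of the target.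

Step 4
Reactants: 6 methyl (2E,6E,8R)-8-hydroxy-3,7,11-trimethyl-10-oxododeca-2,6,11-trienoate
Product: 7 methyl (2E,6E,8R)-8-[(tert-butyldimethylsilyl)oxy]-3,7,11-trimethyl-10-oxododeca-2,6,11-trienoate
Conditions: TBSOTf, 2,6-lutidine, CH2Cl2, −78 °C
Reagents that add atoms: tert-butyldimethylsilyl triflate CC(C)(C)[Si](C)(C)OS(=O)(=O)C(F)(F)F
Why: Silylation of the secondary alcohol with the silyl triflate at low temperature should outrun oxa-Michael closure onto the isopropenyl ketone, and the silyl ether later serves as the control element of the cycloaddition.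

Step 5
Reactants: 7 methyl (2E,6E,8R)-8-[(tert-butyldimethylsilyl)oxy]-3,7,11-trimethyl-10-oxododeca-2,6,11-trienoate
Product: 8 (2E,6E,8R)-8-[(tert-butyldimethylsilyl)oxy]-3,7,11-trimethyl-10-oxododeca-2,6,11-trienoic acid
Conditions: Me3SnOH, 1,2-dichloroethane, 80 °C; dilute HCl wash
Reagents that add atoms: trimethyltin hydroxide C[Sn](C)(C)O
Why: Ester hydrolysis with trimethyltin hydroxide runs under near-neutral conditions, which should spare the β-silyloxy ketone (no elimination) and the enone.

Step 6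
Reactants: 8 (2E,6E,8R)-8-[(tert-butyldimethylsilyl)oxy]-3,7,11-trimethyl-10-oxododeca-2,6,11-trienoic acid
Product: 11 (1R,5S,7S)-7-[(1R)-1-[(tert-butyldimethylsilyl)oxy]-4-methyl-3-oxopent-4-en-1-yl]-7-methyl-2-methylidenebicyclo[3.1.1]heptan-6-one, via acid chloride 9 (not isolated), via vinylketene 10 (not isolated)
Conditions: 1-chloro-N,N,2-trimethylprop-1-en-1-amine, CH2Cl2, 0 °C → rt; then slow addition to Et3N, toluene, 110 °C (high dilution, BHT)
Reagents that add atoms: none
Why: Intramolecular ketene–alkene [2+2] cycloaddition (vinylketene 10 by 1,4-dehydrochlorination of 9; crossed mode, the rule when the distal alkene carbon is the more substituted one): the ketene carbonyl carbon bonds to chain C6 and the ketene α-carbon to C7, the (6E) geometry is transferred suprafacially so that the methyl group ends syn and the side chain anti to the three-carbon bridge, and the ketene is expected to approach the alkene face anti to the C8–OSi bond in the conformer that keeps the C9 methylene anti to the vinylic methyl group and H8 between that methyl group and the incoming ketene carbon, which sets the three ring stereocentres relative to C8.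

Step 7
Reactants: 11 (1R,5S,7S)-7-[(1R)-1-[(tert-butyldimethylsilyl)oxy]-4-methyl-3-oxopent-4-en-1-yl]-7-methyl-2-methylidenebicyclo[3.1.1]heptan-6-one
Product: 13 (9R)-9-[(tert-butyldimethylsilyl)oxy]-5-hydroxylongipin-3(15)-en-7-one, via copper enolate 12 (not isolated)
Conditions: [(Ph3P)CuH]6 (Stryker's reagent), toluene, −40 → 0 °C; then aq. NH4Cl
Reagents that add atoms: none
Why: Copper hydride adds hydrogen to the unsubstituted β-carbon of the isopropenyl ketone (1,4-reduction), which gives the fully substituted copper enolate 12 at C6 regiospecifically, and this enolate adds to the strained C5 cyclobutanone carbonyl to form the C5–C6 bond and, after protonation, the tertiary alcohol. The closest known reaction type is the copper hydride reductive aldol cyclisation of keto-enones, an intramolecular aldol addition that is driven here by release of the sp2 strain of the bicyclo[3.1.1]heptan-6-one carbonyl. The seven-membered ring closes in the 7-(enolendo)-exo-trig mode and no other ring is formed. The only new stereocentre, C5, is controlled by the tether: the C10 chain is axial on the cyclobutane and anti to the C1–C3 bridge, so C6 can reach only the carbonyl face anti to that bridge, which puts C6 axial and the oxygen equatorial. The step needs chemoselectivity (1,4-reduction of the unhindered enone before 1,2-reduction of the cyclobutanone, secured by the soft hydride at low temperature) and regioselective enolate formation (C6, not C8, secured because the enolate is made by reduction and not by deprotonation, so that no proton transfer to C8 and no β-elimination of the silyloxy group can occur).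

Step 8
Reactants: 13 (9R)-9-[(tert-butyldimethylsilyl)oxy]-5-hydroxylongipin-3(15)-en-7-one
Product: 14 methyl (9R)-9-[(tert-butyldimethylsilyl)oxy]-7-oxolongipin-3(15)-en-5-yl oxalate
Conditions: ClC(O)CO2Me, Et3N, DMAP, CH2Cl2, 0 °C → rt
Reagents that add atoms: methyl chlorooxoacetate COC(=O)C(=O)Cl
Why: Acylation of the tertiary cyclobutanol with the small, very reactive chlorooxoacetate under amine/DMAP catalysis avoids the free alkoxide (and with it retro-aldol or fragmentation of the strained ring) and gives a radical precursor that cannot eliminate, because the three neighbouring carbons are two bridgeheads and a quaternary carbon.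

Step 9
Reactants: 14 methyl (9R)-9-[(tert-butyldimethylsilyl)oxy]-7-oxolongipin-3(15)-en-5-yl oxalate
Product: 15 (9R)-9-[(tert-butyldimethylsilyl)oxy]longipin-3(15)-en-7-one
Conditions: Bu3SnH (high concentration), AIBN, toluene, 100 °C
Reagents that add atoms: none
Why: Radical deoxygenation of a tertiary alkyl methyl oxalate (Barton–McCombie-type chain): the C5 cyclobutyl radical should be reduced by the concentrated stannane before it can rearrange, and hydrogen can enter only from the outer face because C6 is held axial by the seven-membered ring, so C5 keeps its configuration.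

Step 10
Reactants: 15 (9R)-9-[(tert-butyldimethylsilyl)oxy]longipin-3(15)-en-7-one
Product: 16 (9R)-9-[(tert-butyldimethylsilyl)oxy]longipin-2-en-7-one
Conditions: RhCl3·3H2O (cat.), EtOH, 80 °C
Reagents that add atoms: none
Why: Rhodium hydride-catalysed alkene isomerisation should move the exocyclic double bond into the ring (C2=C3), the more stable trisubstituted position and the only one available because C4 is a bridgehead.

Step 11
Reactants: 16 (9R)-9-[(tert-butyldimethylsilyl)oxy]longipin-2-en-7-one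
Product: 17 (7R,9R)-9-[(tert-butyldimethylsilyl)oxy]longipin-2-en-7-ol
Conditions: (S)-Me-CBS (cat.), catecholborane, toluene, −78 → −40 °C; aq. NaOH work-up
Reagents that add atoms: none
Why: Corey–Bakshi–Shibata reduction: the ketone is flanked by the quaternary C6 (large) and the C8 methylene (small), so the (S)-oxazaborolidine should deliver hydride to give the (7R)-alcohol under reagent control, and material of the minor enantiomeric series left from step 3 becomes a separable diastereomer here.

Step 12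
Reactants: 17 (7R,9R)-9-[(tert-butyldimethylsilyl)oxy]longipin-2-en-7-ol; 18 methacryloyl chloride
Product: 19 (7R,9R)-9-[(tert-butyldimethylsilyl)oxy]longipin-2-en-7-yl methacrylate
Conditions: Et3N, DMAP (cat.), CH2Cl2, 0 °C → rt
Reagents that add atoms: none
Why: DMAP-catalysed acylation of the only free hydroxyl group with the acid chloride installs the C7 methacrylate.

Step 13
Reactants: 19 (7R,9R)-9-[(tert-butyldimethylsilyl)oxy]longipin-2-en-7-yl methacrylate
Product: 20 (7R,9R)-9-[(tert-butyldimethylsilyl)oxy]-1-oxolongipin-2-en-7-yl methacrylate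
Conditions: CrO3, 3,5-dimethylpyrazole, CH2Cl2, −20 °C
Reagents that add atoms: chromium trioxide O=[Cr](=O)=O
Why: Chromium(VI)–dimethylpyrazole allylic oxidation should convert the ring methylene C1 next to the electron-rich trisubstituted alkene into the enone carbonyl, while the electron-poor methacrylate alkene, the bridgehead C4–H and the silyl ether are not attacked.

Step 14
Reactants: 20 (7R,9R)-9-[(tert-butyldimethylsilyl)oxy]-1-oxolongipin-2-en-7-yl methacrylate
Product: 21 (7R,9R)-9-hydroxy-1-oxolongipin-2-en-7-yl methacrylate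
Conditions: HF·pyridine, THF, 0 °C → rt
Reagents that add atoms: none
Why: Desilylation with HF·pyridine under mildly acidic conditions should free the C9 hydroxyl without acyl migration, which the trans-1,3 arrangement of the two oxygens on the seven-membered ring also disfavours.

Step 15
Reactants: 21 (7R,9R)-9-hydroxy-1-oxolongipin-2-en-7-yl methacrylate; 22 angelic acid
Product: 24 (4R,5S,7R,9R,10R,11R)-9-angeloyloxy-7-methacryloyloxylongipin-2-en-1-one (CNP0317071.1), via mixed anhydride 23 (not isolated)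
Conditions: 22, 2,4,6-trichlorobenzoyl chloride, Et3N, toluene, rt; then 21, 80 °C
Reagents that add atoms: none
Why: Yamaguchi-type esterification through the mixed anhydride 23 without a nucleophilic catalyst should acylate the hindered C9 alcohol with retention of the (Z) geometry of the angeloyl group (no isomerisation to the tiglate).

**Compound list**

1 | methyl geranate, methyl (2E)-3,7-dimethylocta-2,6-dienoate | COC(=O)/C=C(\C)CCC=C(C)C | starting material
2 | methyl (2E,6E)-8-hydroxy-3,7-dimethylocta-2,6-dienoate | COC(=O)/C=C(\C)CC/C=C(\C)CO | intermediate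
3 | methyl (2E,6E)-3,7-dimethyl-8-oxoocta-2,6-dienoate | COC(=O)/C=C(\C)CC/C=C(\C)C=O | intermediate
4 | 3-methylbut-3-en-2-one (methyl isopropenyl ketone) | CC(=O)C(C)=C | starting material
5 | 3-methylbuta-1,3-dien-2-yl diisopinocampheylborinate (formed in the flask) | C=C(C)C(=C)OB([C@@H]1C[C@@H]2C[C@H]([C@H]1C)C2(C)C)[C@@H]1C[C@@H]2C[C@H]([C@H]1C)C2(C)C | intermediate
6 | methyl (2E,6E,8R)-8-hydroxy-3,7,11-trimethyl-10-oxododeca-2,6,11-trienoate | COC(=O)/C=C(\C)CC/C=C(\C)[C@H](O)CC(=O)C(C)=C | intermediate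
7 | methyl (2E,6E,8R)-8-[(tert-butyldimethylsilyl)oxy]-3,7,11-trimethyl-10-oxododeca-2,6,11-trienoate | COC(=O)/C=C(\C)CC/C=C(\C)[C@H](O[Si](C)(C)C(C)(C)C)CC(=O)C(C)=C | intermediate
8 | (2E,6E,8R)-8-[(tert-butyldimethylsilyl)oxy]-3,7,11-trimethyl-10-oxododeca-2,6,11-trienoic acid | OC(=O)/C=C(\C)CC/C=C(\C)[C@H](O[Si](C)(C)C(C)(C)C)CC(=O)C(C)=C | intermediate
9 | acid chloride of 8 (formed in the flask) | ClC(=O)/C=C(\C)CC/C=C(\C)[C@H](O[Si](C)(C)C(C)(C)C)CC(=O)C(C)=C | intermediate
10 | vinylketene, (6E,8R)-8-[(tert-butyldimethylsilyl)oxy]-7,11-dimethyl-3-methylidene-10-oxododeca-1,6,11-trien-1-one (formed in the flask) | O=C=CC(=C)CC/C=C(\C)[C@H](O[Si](C)(C)C(C)(C)C)CC(=O)C(C)=C | intermediate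
11 | (1R,5S,7S)-7-[(1R)-1-[(tert-butyldimethylsilyl)oxy]-4-methyl-3-oxopent-4-en-1-yl]-7-methyl-2-methylidenebicyclo[3.1.1]heptan-6-one (7-methyl syn, side chain anti to the C2–C4 bridge) | C=C(C)C(=O)C[C@@H](O[Si](C)(C)C(C)(C)C)[C@@]2(C)[C@@H]3CCC(=C)[C@H]2C3=O | intermediate
12 | triphenylphosphine-ligated copper(I) enolate of 11 at C6/C7 (formed in the flask) | CC(C)=C(O[Cu]P(c1ccccc1)(c1ccccc1)c1ccccc1)C[C@@H](O[Si](C)(C)C(C)(C)C)[C@@]2(C)[C@@H]3CCC(=C)[C@H]2C3=O | intermediate
13 | (9R)-9-[(tert-butyldimethylsilyl)oxy]-5-hydroxylongipin-3(15)-en-7-one (C4, C10, C11 as in the target; 5-OH equatorial, C6 axial on the cyclobutane) | O=C1C[C@@H](O[Si](C)(C)C(C)(C)C)[C@@]2(C)[C@@H]3CCC(=C)[C@H]2[C@]3(O)C1(C)C | intermediate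
14 | methyl (9R)-9-[(tert-butyldimethylsilyl)oxy]-7-oxolongipin-3(15)-en-5-yl oxalate | O=C1C[C@@H](O[Si](C)(C)C(C)(C)C)[C@@]2(C)[C@@H]3CCC(=C)[C@H]2[C@]3(OC(=O)C(=O)OC)C1(C)C | intermediate
15 | (9R)-9-[(tert-butyldimethylsilyl)oxy]longipin-3(15)-en-7-one (C4, C5, C10, C11 as in the target) | O=C1C[C@@H](O[Si](C)(C)C(C)(C)C)[C@@]2(C)[C@@H]3CCC(=C)[C@H]2[C@@H]3C1(C)C | intermediate
16 | (9R)-9-[(tert-butyldimethylsilyl)oxy]longipin-2-en-7-one | O=C1C[C@@H](O[Si](C)(C)C(C)(C)C)[C@@]2(C)[C@@H]3CC=C(C)[C@H]2[C@@H]3C1(C)C | intermediate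
17 | (7R,9R)-9-[(tert-butyldimethylsilyl)oxy]longipin-2-en-7-ol | O[C@@H]1C[C@@H](O[Si](C)(C)C(C)(C)C)[C@@]2(C)[C@@H]3CC=C(C)[C@H]2[C@@H]3C1(C)C | intermediate
18 | methacryloyl chloride | C=C(C)C(=O)Cl | starting material
19 | (7R,9R)-9-[(tert-butyldimethylsilyl)oxy]longipin-2-en-7-yl methacrylate | C=C(C)C(=O)O[C@@H]1C[C@@H](O[Si](C)(C)C(C)(C)C)[C@@]2(C)[C@@H]3CC=C(C)[C@H]2[C@@H]3C1(C)C | intermediate
20 | (7R,9R)-9-[(tert-butyldimethylsilyl)oxy]-1-oxolongipin-2-en-7-yl methacrylate | C=C(C)C(=O)O[C@@H]1C[C@@H](O[Si](C)(C)C(C)(C)C)[C@@]2(C)[C@@H]3C(=O)C=C(C)[C@H]2[C@@H]3C1(C)C | intermediate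
21 | (7R,9R)-9-hydroxy-1-oxolongipin-2-en-7-yl methacrylate | C=C(C)C(=O)O[C@@H]1C[C@@H](O)[C@@]2(C)[C@@H]3C(=O)C=C(C)[C@H]2[C@@H]3C1(C)C | intermediate
22 | angelic acid, (Z)-2-methylbut-2-enoic acid | C/C=C(/C)C(=O)O | starting material
23 | angelic 2,4,6-trichlorobenzoic anhydride (formed in the flask) | C/C=C(/C)C(=O)OC(=O)c1c(Cl)cc(Cl)cc1Cl | intermediate
24 | (4R,5S,7R,9R,10R,11R)-9-angeloyloxy-7-methacryloyloxylongipin-2-en-1-one (CNP0317071.1) | C=C(C)C(=O)O[C@@H]1C[C@@H](OC(=O)/C(C)=C\C)[C@@]2(C)[C@@H]3C(=O)C=C(C)[C@H]2[C@@H]3C1(C)C | target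

**Count and risks**

Total step count: 15. Longest linear sequence: 15 steps (1 → 24).

Steps most likely to fail:

Step 6. The ketene may add to the other alkene face relative to the silyloxy stereocentre (poor or reversed facial selectivity), which would put the ring stereocentres in the enantiomeric series relative to C9. The fallback sets out from 3 and comes back at 19: the aldol of step 3 is run with (+)-Ipc2BCl to give the (8S)-aldol F1, which is silylated to the TBS ether F2 and hydrolysed to the acid F3. F3 is cyclised as in step 6 through the acid chloride F4 and the vinylketene F5; with the reversed facial preference the major cycloadduct is then the side-chain epimer F6, which carries the natural configuration of the bicyclic core. Steps 7 to 12 applied to F6 should give, through the copper enolate F7, the hydroxy ketone F8, the oxalate F9, the ketone F10, its endocyclic alkene isomer F11, the (7R)-alcohol F12 and the methacrylate F13. The silyl ether of F13 is cleaved (HF·pyridine) to the (9S)-alcohol F14, which is oxidised (Dess–Martin periodinane) to the 9-ketone F15; a reagent-controlled CBS reduction [(S)-Me-CBS, catecholborane; quaternary C10 large, C8 methylene small] should give the (9R)-alcohol F16, and silylation (TBSOTf, 2,6-lutidine) returns 19.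

Step 7. The copper hydride may attack the strained cyclobutanone carbonyl (1,2-reduction), or the copper enolate may be protonated before the seven-membered ring closes. The fallback sets out from 11 and comes back at 13: rhodium-catalysed 1,4-hydrosilylation of the isopropenyl ketone [(Ph3P)3RhCl, Et3SiH] gives the isolated triethylsilyl enol ether F17, and fluoride (TASF, THF, −78 °C, then aq. NH4Cl) liberates the naked enolate for a fluoride-promoted intramolecular aldol addition to 13.

Step 9. The C5 radical has the C7 carbonyl in the β-position and may undergo 1,2-acyl migration (ring contraction) in competition with hydrogen transfer. The fallback sets out from 13 and comes back at 17: CBS reduction of the C7 ketone first [(S)-Me-CBS, excess catecholborane] gives the diol F18; the secondary hydroxyl is silylated (TESCl, imidazole) to the triethylsilyl ether F19; the tertiary hydroxyl is converted into the methyl oxalate F20 and removed (Bu3SnH, AIBN) to give F21, in which no acyl group stands next to the radical; alkene isomerisation (RhCl3·3H2O, EtOH) gives F22, and selective removal of the triethylsilyl group (PPTS, MeOH) gives 17.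

**Further compounds**

F1 | step 6 | methyl (2E,6E,8S)-8-hydroxy-3,7,11-trimethyl-10-oxododeca-2,6,11-trienoate | COC(=O)/C=C(\C)CC/C=C(\C)[C@@H](O)CC(=O)C(C)=C
F2 | step 6 | methyl (2E,6E,8S)-8-[(tert-butyldimethylsilyl)oxy]-3,7,11-trimethyl-10-oxododeca-2,6,11-trienoate | COC(=O)/C=C(\C)CC/C=C(\C)[C@@H](O[Si](C)(C)C(C)(C)C)CC(=O)C(C)=C
F3 | step 6 | (2E,6E,8S)-8-[(tert-butyldimethylsilyl)oxy]-3,7,11-trimethyl-10-oxododeca-2,6,11-trienoic acid | OC(=O)/C=C(\C)CC/C=C(\C)[C@@H](O[Si](C)(C)C(C)(C)C)CC(=O)C(C)=C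
F4 | step 6 | acid chloride of F3 | ClC(=O)/C=C(\C)CC/C=C(\C)[C@@H](O[Si](C)(C)C(C)(C)C)CC(=O)C(C)=C
F5 | step 6 | vinylketene, (6E,8S)-8-[(tert-butyldimethylsilyl)oxy]-7,11-dimethyl-3-methylidene-10-oxododeca-1,6,11-trien-1-one | O=C=CC(=C)CC/C=C(\C)[C@@H](O[Si](C)(C)C(C)(C)C)CC(=O)C(C)=C
F6 | step 6 | (1R,5S,7S)-7-[(1S)-1-[(tert-butyldimethylsilyl)oxy]-4-methyl-3-oxopent-4-en-1-yl]-7-methyl-2-methylidenebicyclo[3.1.1]heptan-6-one | C=C(C)C(=O)C[C@H](O[Si](C)(C)C(C)(C)C)[C@@]2(C)[C@@H]3CCC(=C)[C@H]2C3=O
F7 | step 6 | triphenylphosphine-ligated copper(I) enolate of F6 | CC(C)=C(O[Cu]P(c1ccccc1)(c1ccccc1)c1ccccc1)C[C@H](O[Si](C)(C)C(C)(C)C)[C@@]2(C)[C@@H]3CCC(=C)[C@H]2C3=O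
F8 | step 6 | (9S)-9-[(tert-butyldimethylsilyl)oxy]-5-hydroxylongipin-3(15)-en-7-one | O=C1C[C@H](O[Si](C)(C)C(C)(C)C)[C@@]2(C)[C@@H]3CCC(=C)[C@H]2[C@]3(O)C1(C)C
F9 | step 6 | methyl (9S)-9-[(tert-butyldimethylsilyl)oxy]-7-oxolongipin-3(15)-en-5-yl oxalate | O=C1C[C@H](O[Si](C)(C)C(C)(C)C)[C@@]2(C)[C@@H]3CCC(=C)[C@H]2[C@]3(OC(=O)C(=O)OC)C1(C)C
F10 | step 6 | (9S)-9-[(tert-butyldimethylsilyl)oxy]longipin-3(15)-en-7-one | O=C1C[C@H](O[Si](C)(C)C(C)(C)C)[C@@]2(C)[C@@H]3CCC(=C)[C@H]2[C@@H]3C1(C)C
F11 | step 6 | (9S)-9-[(tert-butyldimethylsilyl)oxy]longipin-2-en-7-one | O=C1C[C@H](O[Si](C)(C)C(C)(C)C)[C@@]2(C)[C@@H]3CC=C(C)[C@H]2[C@@H]3C1(C)C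
F12 | step 6 | (7R,9S)-9-[(tert-butyldimethylsilyl)oxy]longipin-2-en-7-ol | O[C@@H]1C[C@H](O[Si](C)(C)C(C)(C)C)[C@@]2(C)[C@@H]3CC=C(C)[C@H]2[C@@H]3C1(C)C
F13 | step 6 | (7R,9S)-9-[(tert-butyldimethylsilyl)oxy]longipin-2-en-7-yl methacrylate | C=C(C)C(=O)O[C@@H]1C[C@H](O[Si](C)(C)C(C)(C)C)[C@@]2(C)[C@@H]3CC=C(C)[C@H]2[C@@H]3C1(C)C
F14 | step 6 | (7R,9S)-9-hydroxylongipin-2-en-7-yl methacrylate | C=C(C)C(=O)O[C@@H]1C[C@H](O)[C@@]2(C)[C@@H]3CC=C(C)[C@H]2[C@@H]3C1(C)C
F15 | step 6 | (7R)-9-oxolongipin-2-en-7-yl methacrylate | C=C(C)C(=O)O[C@@H]1CC(=O)[C@@]2(C)[C@@H]3CC=C(C)[C@H]2[C@@H]3C1(C)C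
F16 | step 6 | (7R,9R)-9-hydroxylongipin-2-en-7-yl methacrylate | C=C(C)C(=O)O[C@@H]1C[C@@H](O)[C@@]2(C)[C@@H]3CC=C(C)[C@H]2[C@@H]3C1(C)C
F17 | step 7 | triethylsilyl enol ether of 11 at C6/C7 | CC(C)=C(O[Si](CC)(CC)CC)C[C@@H](O[Si](C)(C)C(C)(C)C)[C@@]2(C)[C@@H]3CCC(=C)[C@H]2C3=O
F18 | step 9 | (7R,9R)-9-[(tert-butyldimethylsilyl)oxy]longipin-3(15)-ene-5,7-diol | O[C@@H]1C[C@@H](O[Si](C)(C)C(C)(C)C)[C@@]2(C)[C@@H]3CCC(=C)[C@H]2[C@]3(O)C1(C)C
F19 | step 9 | (7R,9R)-9-[(tert-butyldimethylsilyl)oxy]-7-[(triethylsilyl)oxy]longipin-3(15)-en-5-ol | CC[Si](CC)(CC)O[C@@H]1C[C@@H](O[Si](C)(C)C(C)(C)C)[C@@]2(C)[C@@H]3CCC(=C)[C@H]2[C@]3(O)C1(C)C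
F20 | step 9 | methyl (7R,9R)-9-[(tert-butyldimethylsilyl)oxy]-7-[(triethylsilyl)oxy]longipin-3(15)-en-5-yl oxalate | CC[Si](CC)(CC)O[C@@H]1C[C@@H](O[Si](C)(C)C(C)(C)C)[C@@]2(C)[C@@H]3CCC(=C)[C@H]2[C@]3(OC(=O)C(=O)OC)C1(C)C
F21 | step 9 | (7R,9R)-9-[(tert-butyldimethylsilyl)oxy]-7-[(triethylsilyl)oxy]longipin-3(15)-ene | CC[Si](CC)(CC)O[C@@H]1C[C@@H](O[Si](C)(C)C(C)(C)C)[C@@]2(C)[C@@H]3CCC(=C)[C@H]2[C@@H]3C1(C)C
F22 | step 9 | (7R,9R)-9-[(tert-butyldimethylsilyl)oxy]-7-[(triethylsilyl)oxy]longipin-2-ene | CC[Si](CC)(CC)O[C@@H]1C[C@@H](O[Si](C)(C)C(C)(C)C)[C@@]2(C)[C@@H]3CC=C(C)[C@H]2[C@@H]3C1(C)C
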